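## The problem

The target is a 2,3,4,7-tetrahydrooxepine (O1, C2, C3, C4, C5=C6, C7). C2 is fully substituted: it carries O1, a free carboxylic acid and a CH2–C(=O) arm ending in a 2,5-dihydroxyphenyl ring. C6 carries a (3E)-4-methylpent-3-enyl chain (C8 to C12, methyl on C11) whose C12 oxygen is acylated by (E)-4-hydroxycinnamic acid. C2 is the only stereocentre, so no other centre can set or repair it, and it must come from an enantioselective bond formation at a prochiral carbon. Because O1 sits β to the aryl ketone, any base able to enolise that ketone can open the ring by retro-oxa-Michael elimination and erase the centre. The ring is seven-membered, and its double bond must lie at C5=C6 and not at C6=C7, where it would be an enol ether. The hydroquinone oxidises once free, the allylic cinnamate does not tolerate hydroxide, strong nucleophiles or zerovalent palladium, and the acid must be released beside that ester; saponification, hydrogenolysis and allyl-type protection are therefore excluded at the end. Two features open the way: C6 is a single carbon between C5 and the oxygen-bound C7, so without it C5 and C7 form the enol ether of a 3,4-dihydro-2H-pyran, and C6 can be put back as a dihalocarbene whose cyclopropane opens to the seven-membered ring with a halogen on C6; and the CH2–C(=O)–aryl arm is the hydrate of an arylalkyne lying γ to the ester carbonyl, so C2 can be made by alkynylation of an α-keto ester and the ketone unmasked later under ester direction.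

## Retrosynthesis

**Disconnection 1 (31 to 30; three aryl O–Si bonds and the ester C–O bond at C1).** The last step has to free three phenols and one acid without touching the cinnamate. Fluoride-labile groups on all four positions do this in one operation, whereas an alkyl ester would need hydroxide and a benzyl or allyl ester would need hydrogen or zerovalent palladium. Compound 30 therefore carries two aryl TIPS ethers, one aryl TBS ether and a 2-(trimethylsilyl)ethyl ester. The forward step needs fluoride that is buffered so that the β-alkoxy ketone is not enolised.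

**Disconnection 2 (30 to 26 and 29; acyl–O bond at C12).** The cinnamate is a Michael acceptor and an allylic ester, so it is attached after all organometallic steps. Alcohol 26 and acid 29 are joined by carbodiimide esterification; 29 comes from 4-hydroxycinnamic acid 27 through the bis-silyl compound 28. The forward step needs only a weakly basic acyl-transfer catalyst.

**Disconnection 3 (26 via 25 to 19 and 24; C6–C8).** Cutting the sp2–sp3 bond at C6 removes the whole side chain and leaves an alkenyl bromide. This cut is preferred over a cut inside the chain because the ring expansion below leaves a bromine on C6 anyway. The alkylzinc 24 comes from bromide 23, the silyl ether of allylic alcohol 22, which is made by allylic oxidation of 5-bromo-2-methylpent-2-ene 20 (over-oxidised enal 21 is reduced back). The forward Negishi coupling must leave a ketone, an ester and silyl ethers alone, which alkylzinc halides do.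

**Disconnection 4 (19 to 18; the C=O bond of the aryl ketone).** The ketone is taken back to an arylalkyne. In 18 the alkyne is a 3-alkynoate, so the ester carbonyl can deliver oxygen to the aryl-bearing carbon and fix the regiochemistry. Hydration is placed before the coupling, while the only alkene present is the electron-poor bromoalkene, so that enyne cycloisomerisation with a trisubstituted ring alkene cannot compete. It is placed after the acetal reduction because a silane with a Lewis acid would reduce an electron-rich aryl ketone.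

**Disconnection 5 (18 via 17 to 16, then 16 to 14 and 15; C7–H, then the C5–C7 bond re-formed, then both bonds to C6).** The C7 methylene of 18 is taken back to the methyl acetal 17. Acetal 17 is the product of electrocyclic opening of the gem-dibromocyclopropane 16, and 16 is the dibromocarbene adduct of dihydropyran 14 with bromoform 15. Direct seven-ring closures are weaker here: etherification of the hindered tertiary alcohol onto an allylic carbon is slow, and ring-closing metathesis would meet the arylalkyne in an enyne pathway. The ring expansion instead starts from an easily closed six-membered ring, places the alkene at C5=C6 by mechanism and leaves the coupling handle on C6. The forward step needs the endo bromide to leave, the ring-fusion bond to break and the cation to be captured at C7.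

**Disconnection 6 (14 via 12 to 10; the enol ether C=C, then the O1–C7 bond and the C7 carbonyl).** Dihydropyran 14 is the dehydration product of lactol 12 (through anomeric mesylate 13). Lactol 12 is the closed form of the δ-hydroxy aldehyde 11, which results from cleaving the terminal alkene of 10. The forward oxidation must take a monosubstituted alkene in the presence of an internal alkyne.

**Disconnection 7 (10 to 6 and 9; C2–C(sp)).** This is the only stereogenic bond formation. Adding the arylacetylene 9 to the ketone of α-keto ester 6 builds the quaternary centre, brings in the arene and leaves the ketone arm masked in a form that cannot undergo retro-aldol. An aldol construction of the C2–CH2 bond would give a β-hydroxy ketone that fragments easily. The forward step needs a chiral zinc catalyst that distinguishes the faces of an aliphatic keto ester.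

**Disconnection 8 (6 to 3 and 4; 3 to 1 and 2; 9 via 8 to 7).** Keto ester 6 comes from mono-addition of the Grignard reagent 5, made from 5-bromopent-1-ene 4, to the oxalate 3. The symmetrical diester 3 is assembled from one molecule of oxalyl chloride 1 and two molecules of 2-(trimethylsilyl)ethanol 2; one of the two alkoxy groups is given back in the Grignard step. Alkyne 9 comes from one-carbon homologation of aldehyde 8, the bis-TIPS ether of 2,5-dihydroxybenzaldehyde 7. TIPS is used on the hydroquinone because aryl TBS ethers are the more labile towards the alkoxide of the carbene step.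

## Roads not taken

**Alternative 1: the hydroquinone ring built last by cycloaddition.** The cut removes two C–C bonds of the arene. A terminal ynone A1, already carrying oxepine, side chain and cinnamate, would react with 2-methoxyfuran A2; the oxanorbornadiene opens at the methoxy-bearing bridgehead and tautomerises to the 5-hydroxy-2-methoxyphenyl ketone A3. Its merit is real: no electron-rich hydroquinone ether has to pass carbene, silver, Lewis-acid or gold steps, and the ketone position follows from the construction and needs no regioselective hydration. On this point it is better than the chosen plan. Its weak points are that A3 still has an aryl methyl ether ortho to the ketone, whose removal needs a boron trihalide in the presence of the allylic cinnamate and the allylic ring ether. In addition, A1 is a strong Michael acceptor next to an enolisable β-alkoxy methylene, and the step forms neither the oxepine nor C2, which would still have to be solved. The chosen plan answers with an arene that arrives in the same step that sets C2 and with phenol protection that leaves in the final fluoride step.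

**Alternative 2: vinylsilane-terminated oxocarbenium cyclisation.** The cut is C6–C7. SnCl4 would ionise the methoxymethyl ether of the C2 alcohol in the (Z)-vinylsilane A4; the oxocarbenium carbon attacks the silicon-bearing C6, the silyl group leaves, and the oxepine A5 results with the side chain already in place. This is more convergent than the chosen plan, which spends four steps (carbene addition, expansion, acetal reduction, coupling) on what A4 to A5 does in one, and the alkene position is equally secure. Against it, A4 needs a stereodefined trisubstituted vinylsilane, since only the isomer with silicon cis to the tether can close. It also needs a methoxymethyl ether on a hindered tertiary α-hydroxy ester, and an asymmetric construction of C2 with the ketone arm present as a retro-aldol-prone β-hydroxy ketone. SnCl4 would meet an aryl ketone, a β-alkoxy ketone and four silyl ethers. The chosen plan sets against the longer ring sequence a cheap C6 source (bromoform), a late and variable side-chain coupling, and a C2 synthesis by a known catalytic reaction.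

**Alternative 3: rhodium carbenoid O–H insertion.** The cut is O1–C7. Rh2(OAc)4 would decompose the diazoketone A6 and the C2 hydroxyl inserts into the carbenoid to give the oxepanone A7, whose ketone sits on C6 in target numbering. Ring closure by O–H insertion is as dependable as the ring expansion and accepts tertiary alcohols, and it forms the ring in a single step from an acyclic compound. The weak points lie after it: the C6 ketone of A7 must become a C5=C6 alkene bearing carbon, and enol triflate formation has to choose C5 over the oxygen-activated C7, a regiochemical question that the ring expansion settles by mechanism. A6 also needs diazo chemistry and a dioxolane on a hindered aryl ketone, whose later acid removal exposes the β-alkoxy ketone. The chosen plan needs one step more to reach the ring but delivers the alkene and the coupling handle in the right place without a selectivity question.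

Key step: step 9

Assumption: the facial sense of the zinc amino-alcohol catalyst on an aliphatic 2-oxo ester is not taken as settled; step 5 uses whichever ligand antipode sends the acetylide to the Re face of the ketone (2R product), both antipodes being available.

Abbreviations used in names: TIPSO = triisopropylsilyloxy, TBSO = tert-butyldimethylsilyloxy, TMSE = 2-(trimethylsilyl)ethyl.

## Route

Step 1
Reactants: 1 oxalyl chloride; 2 2-(trimethylsilyl)ethanol
Product: 3 bis[2-(trimethylsilyl)ethyl] oxalate
Conditions: 2 (2.1 equiv in all), pyridine (2.2 equiv), CH2Cl2, 0 °C to rt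
Reagents that add atoms: 2-(trimethylsilyl)ethanol (second equivalent of 2), C[Si](C)(C)CCO
Why: Ester formation from an acid chloride: each of the two acyl chloride groups of oxalyl chloride acylates one molecule of the primary alcohol, so two equivalents of 2 are consumed, with pyridine as HCl scavenger; there is no competing site.

Step 2
Reactants: 4 5-bromopent-1-ene; 3 bis[2-(trimethylsilyl)ethyl] oxalate
Product: 6 TMSE 2-oxohept-6-enoate, via pent-4-enylmagnesium bromide 5 (not isolated)
Conditions: Mg, THF, rt; then added to 3 (excess), THF, −78 °C; aq. NH4Cl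
Reagents that add atoms: none
Why: Grignard mono-addition to a dialkyl oxalate: the magnesium hemiketal alkoxide, chelated by the second ester, should persist at −78 °C until the quench, so the ketone is not attacked twice.

Step 3
Reactants: 7 2,5-dihydroxybenzaldehyde
Product: 8 2,5-bis(TIPSO)benzaldehyde
Conditions: TIPSCl, imidazole, DMF, rt
Reagents that add atoms: triisopropylsilyl chloride, CC(C)[Si](Cl)(C(C)C)C(C)C
Why: Imidazole-mediated silylation of both phenols; aryl TIPS ethers should withstand the alkoxide of step 8 and the acidic steps up to the final fluoride treatment.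

Step 4
Reactants: 8 2,5-bis(TIPSO)benzaldehyde
Product: 9 2-ethynyl-1,4-bis(TIPSO)benzene
Conditions: TMSCHN2, LiN(i-Pr)2, THF, −78 °C to rt
Reagents that add atoms: trimethylsilyldiazomethane, C[Si](C)(C)C=[N+]=[N-]
Why: Colvin rearrangement: the lithiated diazo compound adds to the aldehyde, Peterson elimination gives a diazoalkene, and loss of N2 with 1,2-hydrogen shift of the alkylidene carbene gives the terminal alkyne. The carbonate and methanol of phosphonate-based homologations, which attack aryl silyl ethers, are avoided.

Step 5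
Reactants: 6 TMSE 2-oxohept-6-enoate; 9 2-ethynyl-1,4-bis(TIPSO)benzene
Product: 10 TMSE (2R)-2-{[2,5-bis(TIPSO)phenyl]ethynyl}-2-hydroxyhept-6-enoate
Conditions: Zn(OTf)2 (20 mol %), 2-(dimethylamino)-3-(tert-butyldimethylsilyloxy)-1-(4-nitrophenyl)propan-1-ol (22 mol %, antipode giving Re-face addition), Et3N (30 mol %), toluene, 70 °C
Reagents that add atoms: none
Why: Catalytic asymmetric alkynylation of an α-keto ester by a zinc acetylide formed in situ from the terminal alkyne, Zn(OTf)2 and amine. The keto ester should bind zinc through both carbonyl oxygens beside the chiral amino alkoxide, which leaves the Re face of the ketone open to the acetylide and sets C2 as R, the only stereocentre of the target.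

Step 6
Reactants: 10 TMSE (2R)-2-{[2,5-bis(TIPSO)phenyl]ethynyl}-2-hydroxyhept-6-enoate
Product: 12 TMSE (2R)-2-{[2,5-bis(TIPSO)phenyl]ethynyl}-6-hydroxyoxane-2-carboxylate (both C6 epimers), via hydroxy aldehyde 11 (not isolated)
Conditions: OsO4 (2 mol %), NaIO4, 2,6-lutidine, 1,4-dioxane/H2O (3:1), rt
Reagents that add atoms: osmium tetroxide (catalytic oxygen carrier), O=[Os](=O)(=O)=O; sodium periodate (terminal oxidant), [Na+].[O-]I(=O)(=O)=O
Why: Lemieux–Johnson cleavage: dihydroxylation takes the monosubstituted alkene far faster than the hindered internal arylalkyne, periodate cleaves the diol, and the δ-hydroxy aldehyde should close spontaneously to the six-membered lactol.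

Step 7
Reactants: 12 TMSE (2R)-2-{[2,5-bis(TIPSO)phenyl]ethynyl}-6-hydroxyoxane-2-carboxylate
Product: 14 TMSE (2R)-2-{[2,5-bis(TIPSO)phenyl]ethynyl}-3,4-dihydro-2H-pyran-2-carboxylate, via anomeric mesylate 13 (not isolated)
Conditions: MsCl, Et3N, CH2Cl2, −20 °C; then reflux
Reagents that add atoms: none
Why: Lactol dehydration by sulfonylation of the anomeric hydroxyl and amine-induced elimination through the oxocarbenium ion, the standard way from a 2-hydroxytetrahydropyran to the enol ether; no other hydroxyl is present.

Step 8
Reactants: 14 TMSE (2R)-2-{[2,5-bis(TIPSO)phenyl]ethynyl}-3,4-dihydro-2H-pyran-2-carboxylate; 15 bromoform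
Product: 16 TMSE (3R)-7,7-dibromo-3-{[2,5-bis(TIPSO)phenyl]ethynyl}-2-oxabicyclo[4.1.0]heptane-3-carboxylate (cis-fused; both cyclopropane diastereomers)
Conditions: KOtBu, pentane, −20 to 0 °C
Reagents that add atoms: none
Why: Dibromocarbene, formed by α-elimination from bromoform, adds in a stereospecific [2+1] cycloaddition to the electron-rich enol ether much faster than to the alkyne or the arene. Both faces may be attacked, and both diastereomers are carried on because their ring-fusion centres disappear in step 9.

Step 9
Reactants: 16 TMSE (3R)-7,7-dibromo-3-{[2,5-bis(TIPSO)phenyl]ethynyl}-2-oxabicyclo[4.1.0]heptane-3-carboxylate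
Product: 17 TMSE (2R)-6-bromo-2-{[2,5-bis(TIPSO)phenyl]ethynyl}-7-methoxy-2,3,4,7-tetrahydrooxepine-2-carboxylate (both C7 epimers)
Conditions: AgOAc (2 equiv), MeOH, dark, rt to 45 °C
Reagents that add atoms: methanol, CO
Why: Silver ion assists loss of the endo bromide (the one syn to the pyran ring) while the C5–C7 ring-fusion bond opens in a disrotatory two-electron electrocyclic process, so ionisation and ring enlargement are concerted and no free cyclopropyl cation is involved. The resulting 2-bromoallyl cation over C5–C6–C7 is an oxocarbenium ion at C7 through O1; methanol adds at C7, which carries most of the charge, and acetate takes up the proton. The closest known reaction type is the silver- or base-promoted ring expansion of gem-dihalocyclopropanated glycals and dihydropyrans to 3-halo-2-alkoxy oxepines. The seven-membered ring is not closed by a cyclisation: it arises by cleavage of the bond shared by the three- and six-membered rings, so no medium-ring closure has to be paid for. The ring-fusion bond breaks rather than a lateral cyclopropane bond because of lone-pair assistance from O1 and because, by the Woodward–Hoffmann–DePuy rule, only departure of the endo bromide lets the ring bonds rotate inward; this also enforces the cis C5=C6 alkene and leaves the exo bromine on C6. Both diastereomers of 16 converge, since their centres at C5 and C7 become sp2 in the cation. The new acetal centre at C7 forms without control and is immaterial, because C7 becomes a methylene in step 10, while the quaternary C2 is remote from the cation and untouched. Any anomeric acetate formed by acetate capture is carried along, as it is reduced in the same way.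

Step 10
Reactants: 17 TMSE (2R)-6-bromo-2-{[2,5-bis(TIPSO)phenyl]ethynyl}-7-methoxy-2,3,4,7-tetrahydrooxepine-2-carboxylate
Product: 18 TMSE (2R)-6-bromo-2-{[2,5-bis(TIPSO)phenyl]ethynyl}-2,3,4,7-tetrahydrooxepine-2-carboxylate
Conditions: Et3SiH, BF3·OEt2, CH2Cl2, −78 to −30 °C
Reagents that add atoms: none
Why: Ionic reduction of an unsaturated acetal: BF3 regenerates the oxocarbenium ion and the silane delivers hydride to the oxygen-bearing terminus C7, as in reductive Ferrier-type deoxygenation, so the C5=C6 bromoalkene is kept. The C2–O1 bond should not ionise because the ester destabilises a cation at C2, and the aryl ketone is not yet present to be over-reduced.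

Step 11
Reactants: 18 TMSE (2R)-6-bromo-2-{[2,5-bis(TIPSO)phenyl]ethynyl}-2,3,4,7-tetrahydrooxepine-2-carboxylate
Product: 19 TMSE (2R)-2-{2-[2,5-bis(TIPSO)phenyl]-2-oxoethyl}-6-bromo-2,3,4,7-tetrahydrooxepine-2-carboxylate
Conditions: Ph3PAuNTf2 (5 mol %), 1,4-dioxane/H2O (10:1), 40 °C
Reagents that add atoms: water, O
Why: Carbonyl-assisted gold-catalysed hydration of a 3-alkynoate to a γ-keto ester: the ester carbonyl oxygen attacks the gold-bound alkyne 5-endo-dig at the aryl-bearing carbon, and water opens the cyclic oxocarbenium ion. The donor-substituted arene polarises the alkyne in the same sense, and the bromoalkene is too electron-poor to attack the activated alkyne.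

Step 12
Reactants: 20 5-bromo-2-methylpent-2-ene
Product: 22 (2E)-5-bromo-2-methylpent-2-en-1-ol, via enal 21 (not isolated)
Conditions: SeO2 (cat.), t-BuOOH, salicylic acid (cat.), CH2Cl2, rt; then NaBH4, MeOH, 0 °C
Reagents that add atoms: selenium dioxide, O=[Se]=O; tert-butyl hydroperoxide, CC(C)(C)OO
Why: Riley allylic oxidation (ene reaction, then [2,3]-sigmatropic shift) of a gem-dimethyl trisubstituted alkene takes the methyl group trans to the chain and so gives the E-allylic alcohol; borohydride returns over-oxidised enal to the alcohol.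

Step 13
Reactants: 22 (2E)-5-bromo-2-methylpent-2-en-1-ol
Product: 23 (2E)-5-bromo-1-(TBSO)-2-methylpent-2-ene
Conditions: TBSCl, imidazole, CH2Cl2, 0 °C to rt
Reagents that add atoms: tert-butyldimethylsilyl chloride, CC(C)(C)[Si](C)(C)Cl
Why: Standard silylation of a primary alcohol; an alkyl TBS ether can later be removed by mild acid while aryl TIPS ethers stay.

Step 14
Reactants: 23 (2E)-5-bromo-1-(TBSO)-2-methylpent-2-ene; 19 TMSE (2R)-2-{2-[2,5-bis(TIPSO)phenyl]-2-oxoethyl}-6-bromo-2,3,4,7-tetrahydrooxepine-2-carboxylate
Product: 25 TMSE (2R)-2-{2-[2,5-bis(TIPSO)phenyl]-2-oxoethyl}-6-[(3E)-5-(TBSO)-4-methylpent-3-en-1-yl]-2,3,4,7-tetrahydrooxepine-2-carboxylate, via alkylzinc bromide 24 (not isolated)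
Conditions: Zn dust, LiCl, THF, 50 °C; then 19, PdCl2(dppf) (5 mol %), THF, 50 °C
Reagents that add atoms: none
Why: Zinc inserts into the primary alkyl bromide in the presence of LiCl, and Negishi coupling (oxidative addition of the alkenyl bromide to zerovalent palladium, transmetalation, reductive elimination) forms C6–C8. The bidentate dppf ligand disfavours β-hydride elimination, and alkylzinc halides leave the ketone, the ester and the silyl ethers alone.

Step 15
Reactants: 25 TMSE (2R)-2-{2-[2,5-bis(TIPSO)phenyl]-2-oxoethyl}-6-[(3E)-5-(TBSO)-4-methylpent-3-en-1-yl]-2,3,4,7-tetrahydrooxepine-2-carboxylate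
Product: 26 TMSE (2R)-2-{2-[2,5-bis(TIPSO)phenyl]-2-oxoethyl}-6-[(3E)-5-hydroxy-4-methylpent-3-en-1-yl]-2,3,4,7-tetrahydrooxepine-2-carboxylate
Conditions: CSA (10 mol %), MeOH/CH2Cl2 (1:1), 0 °C
Reagents that add atoms: none
Why: Acid-catalysed methanolysis of a primary allylic alkyl silyl ether; aryl silyl ethers, whose oxygen is far less basic, and the TMSE ester should be stable to catalytic sulfonic acid in cold methanol.

Step 16
Reactants: 27 (E)-4-hydroxycinnamic acid
Product: 29 (E)-4-(TBSO)cinnamic acid, via bis-silylated coumarate 28 (not isolated)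
Conditions: TBSCl, imidazole, DMF, rt; then AcOH/THF/H2O, rt
Reagents that add atoms: tert-butyldimethylsilyl chloride, CC(C)(C)[Si](C)(C)Cl
Why: Phenol and acid are both silylated; the silyl ester is hydrolysed by dilute aqueous acid, under which the aryl silyl ether persists.

Step 17
Reactants: 26 TMSE (2R)-2-{2-[2,5-bis(TIPSO)phenyl]-2-oxoethyl}-6-[(3E)-5-hydroxy-4-methylpent-3-en-1-yl]-2,3,4,7-tetrahydrooxepine-2-carboxylate; 29 (E)-4-(TBSO)cinnamic acid
Product: 30 TMSE (2R)-2-{2-[2,5-bis(TIPSO)phenyl]-2-oxoethyl}-6-[(3E)-4-methyl-5-({(2E)-3-[4-(TBSO)phenyl]prop-2-enoyl}oxy)pent-3-en-1-yl]-2,3,4,7-tetrahydrooxepine-2-carboxylate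
Conditions: EDC·HCl, DMAP, CH2Cl2, 0 °C to rt
Reagents that add atoms: none
Why: Steglich esterification (carbodiimide activation, DMAP acyl transfer) of a primary allylic alcohol; no base strong enough to enolise the β-alkoxy ketone is present.

Step 18
Reactants: 30 TMSE (2R)-2-{2-[2,5-bis(TIPSO)phenyl]-2-oxoethyl}-6-[(3E)-4-methyl-5-({(2E)-3-[4-(TBSO)phenyl]prop-2-enoyl}oxy)pent-3-en-1-yl]-2,3,4,7-tetrahydrooxepine-2-carboxylate
Product: 31 (2R)-2-[2-(2,5-dihydroxyphenyl)-2-oxoethyl]-6-[(3E)-5-{[(2E)-3-(4-hydroxyphenyl)prop-2-enoyl]oxy}-4-methylpent-3-en-1-yl]-2,3,4,7-tetrahydrooxepine-2-carboxylic acid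
Conditions: TBAF, AcOH (1:1), THF, 0 °C to rt; pH 4 buffer work-up
Reagents that add atoms: none
Why: Fluoride-induced desilylation of the three aryl silyl ethers and fragmentation of the 2-(trimethylsilyl)ethyl ester (attack at silicon, loss of ethylene). Acetic acid buffers the medium so that enolisation of the ketone, and with it retro-oxa-Michael opening at C2, and acyl transfer of the cinnamate should be suppressed.

## Compound list

1 | oxalyl chloride | O=C(Cl)C(=O)Cl | starting material
2 | 2-(trimethylsilyl)ethanol | C[Si](C)(C)CCO | starting material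
3 | bis[2-(trimethylsilyl)ethyl] oxalate | C[Si](C)(C)CCOC(=O)C(=O)OCC[Si](C)(C)C | intermediate
4 | 5-bromopent-1-ene | C=CCCCBr | starting material
5 | pent-4-enylmagnesium bromide | C=CCCC[Mg]Br | intermediate
6 | TMSE 2-oxohept-6-enoate | C=CCCCC(=O)C(=O)OCC[Si](C)(C)C | intermediate
7 | 2,5-dihydroxybenzaldehyde | O=Cc1cc(O)ccc1O | starting material
8 | 2,5-bis(TIPSO)benzaldehyde | O=Cc1cc(O[Si](C(C)C)(C(C)C)C(C)C)ccc1O[Si](C(C)C)(C(C)C)C(C)C | intermediate
9 | 2-ethynyl-1,4-bis(TIPSO)benzene | C#Cc1cc(O[Si](C(C)C)(C(C)C)C(C)C)ccc1O[Si](C(C)C)(C(C)C)C(C)C | intermediate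
10 | TMSE (2R)-2-{[2,5-bis(TIPSO)phenyl]ethynyl}-2-hydroxyhept-6-enoate | C=CCCC[C@@](C#Cc1cc(O[Si](C(C)C)(C(C)C)C(C)C)ccc1O[Si](C(C)C)(C(C)C)C(C)C)(C(=O)OCC[Si](C)(C)C)O | intermediate
11 | TMSE (2R)-2-{[2,5-bis(TIPSO)phenyl]ethynyl}-2-hydroxy-6-oxohexanoate | O=CCCC[C@@](C#Cc1cc(O[Si](C(C)C)(C(C)C)C(C)C)ccc1O[Si](C(C)C)(C(C)C)C(C)C)(C(=O)OCC[Si](C)(C)C)O | intermediate
12 | TMSE (2R)-2-{[2,5-bis(TIPSO)phenyl]ethynyl}-6-hydroxyoxane-2-carboxylate (both C6 epimers) | OC1CCC[C@@](C#Cc2cc(O[Si](C(C)C)(C(C)C)C(C)C)ccc2O[Si](C(C)C)(C(C)C)C(C)C)(C(=O)OCC[Si](C)(C)C)O1 | intermediate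
13 | TMSE (2R)-2-{[2,5-bis(TIPSO)phenyl]ethynyl}-6-(methylsulfonyloxy)oxane-2-carboxylate | CS(=O)(=O)OC1CCC[C@@](C#Cc2cc(O[Si](C(C)C)(C(C)C)C(C)C)ccc2O[Si](C(C)C)(C(C)C)C(C)C)(C(=O)OCC[Si](C)(C)C)O1 | intermediate
14 | TMSE (2R)-2-{[2,5-bis(TIPSO)phenyl]ethynyl}-3,4-dihydro-2H-pyran-2-carboxylate | C1=CCC[C@@](C#Cc2cc(O[Si](C(C)C)(C(C)C)C(C)C)ccc2O[Si](C(C)C)(C(C)C)C(C)C)(C(=O)OCC[Si](C)(C)C)O1 | intermediate
15 | bromoform | BrC(Br)Br | starting material
16 | TMSE (3R)-7,7-dibromo-3-{[2,5-bis(TIPSO)phenyl]ethynyl}-2-oxabicyclo[4.1.0]heptane-3-carboxylate (cis-fused, both cyclopropane diastereomers) | BrC1(Br)C2CC[C@@](C#Cc3cc(O[Si](C(C)C)(C(C)C)C(C)C)ccc3O[Si](C(C)C)(C(C)C)C(C)C)(C(=O)OCC[Si](C)(C)C)OC12 | intermediate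
17 | TMSE (2R)-6-bromo-2-{[2,5-bis(TIPSO)phenyl]ethynyl}-7-methoxy-2,3,4,7-tetrahydrooxepine-2-carboxylate (both C7 epimers) | BrC1=CCC[C@@](C#Cc2cc(O[Si](C(C)C)(C(C)C)C(C)C)ccc2O[Si](C(C)C)(C(C)C)C(C)C)(C(=O)OCC[Si](C)(C)C)OC1OC | intermediate
18 | TMSE (2R)-6-bromo-2-{[2,5-bis(TIPSO)phenyl]ethynyl}-2,3,4,7-tetrahydrooxepine-2-carboxylate | BrC1=CCC[C@@](C#Cc2cc(O[Si](C(C)C)(C(C)C)C(C)C)ccc2O[Si](C(C)C)(C(C)C)C(C)C)(C(=O)OCC[Si](C)(C)C)OC1 | intermediate
19 | TMSE (2R)-2-{2-[2,5-bis(TIPSO)phenyl]-2-oxoethyl}-6-bromo-2,3,4,7-tetrahydrooxepine-2-carboxylate | BrC1=CCC[C@@](CC(=O)c2cc(O[Si](C(C)C)(C(C)C)C(C)C)ccc2O[Si](C(C)C)(C(C)C)C(C)C)(C(=O)OCC[Si](C)(C)C)OC1 | intermediate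
20 | 5-bromo-2-methylpent-2-ene | CC(C)=CCCBr | starting material
21 | (2E)-5-bromo-2-methylpent-2-enal | C/C(=C\CCBr)C=O | intermediate
22 | (2E)-5-bromo-2-methylpent-2-en-1-ol | C/C(=C\CCBr)CO | intermediate
23 | (2E)-5-bromo-1-(TBSO)-2-methylpent-2-ene | C/C(=C\CCBr)CO[Si](C)(C)C(C)(C)C | intermediate
24 | [(3E)-5-(TBSO)-4-methylpent-3-en-1-yl]zinc bromide | C/C(=C\CC[Zn]Br)CO[Si](C)(C)C(C)(C)C | intermediate
25 | TMSE (2R)-2-{2-[2,5-bis(TIPSO)phenyl]-2-oxoethyl}-6-[(3E)-5-(TBSO)-4-methylpent-3-en-1-yl]-2,3,4,7-tetrahydrooxepine-2-carboxylate | C/C(=C\CCC1=CCC[C@@](CC(=O)c2cc(O[Si](C(C)C)(C(C)C)C(C)C)ccc2O[Si](C(C)C)(C(C)C)C(C)C)(C(=O)OCC[Si](C)(C)C)OC1)CO[Si](C)(C)C(C)(C)C | intermediate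
26 | TMSE (2R)-2-{2-[2,5-bis(TIPSO)phenyl]-2-oxoethyl}-6-[(3E)-5-hydroxy-4-methylpent-3-en-1-yl]-2,3,4,7-tetrahydrooxepine-2-carboxylate | C/C(=C\CCC1=CCC[C@@](CC(=O)c2cc(O[Si](C(C)C)(C(C)C)C(C)C)ccc2O[Si](C(C)C)(C(C)C)C(C)C)(C(=O)OCC[Si](C)(C)C)OC1)CO | intermediate
27 | (E)-4-hydroxycinnamic acid | O=C(O)/C=C/c1ccc(O)cc1 | starting material
28 | tert-butyldimethylsilyl (E)-4-(TBSO)cinnamate | CC(C)(C)[Si](C)(C)OC(=O)/C=C/c1ccc(O[Si](C)(C)C(C)(C)C)cc1 | intermediate
29 | (E)-4-(TBSO)cinnamic acid | O=C(O)/C=C/c1ccc(O[Si](C)(C)C(C)(C)C)cc1 | intermediate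
30 | TMSE (2R)-2-{2-[2,5-bis(TIPSO)phenyl]-2-oxoethyl}-6-[(3E)-4-methyl-5-({(2E)-3-[4-(TBSO)phenyl]prop-2-enoyl}oxy)pent-3-en-1-yl]-2,3,4,7-tetrahydrooxepine-2-carboxylate | C/C(=C\CCC1=CCC[C@@](CC(=O)c2cc(O[Si](C(C)C)(C(C)C)C(C)C)ccc2O[Si](C(C)C)(C(C)C)C(C)C)(C(=O)OCC[Si](C)(C)C)OC1)COC(=O)/C=C/c1ccc(O[Si](C)(C)C(C)(C)C)cc1 | intermediate
31 | (2R)-2-[2-(2,5-dihydroxyphenyl)-2-oxoethyl]-6-[(3E)-5-{[(2E)-3-(4-hydroxyphenyl)prop-2-enoyl]oxy}-4-methylpent-3-en-1-yl]-2,3,4,7-tetrahydrooxepine-2-carboxylic acid | C/C(=C\CCC1=CCC[C@@](CC(=O)c2cc(O)ccc2O)(C(=O)O)OC1)COC(=O)/C=C/c1ccc(O)cc1 | target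

## Step count and least certain steps

Total: 18 steps. Longest linear sequence: 13 steps (steps 1, 2, 5, 6, 7, 8, 9, 10, 11, 14, 15, 17, 18; the branch through steps 3 and 4 is equally long).

**Step 9 (key step).** The ester and alkynyl groups on C2 lower the donor ability of O1, so ionisation may be slow and need heating. Silver-assisted addition of methanol to the arylalkyne, or proton loss from the cation instead of capture at C7, may then compete. The fallback separates ring opening from capture and drops silver, methanol and the acetal. It sets out from 16, which is heated in pyridine; thermal electrocyclic opening and loss of the C4 proton should give TMSE (2R)-6-bromo-2-{[2,5-bis(TIPSO)phenyl]ethynyl}-2,3-dihydrooxepine-2-carboxylate F1, the known outcome when 7,7-dihalo-2-oxabicyclo[4.1.0]heptanes are heated with amine bases. Ionic hydrogenation of this dienyl ether (Et3SiH, TFA, CH2Cl2, −20 °C) protonates C4, regenerates the oxygen-stabilised allyl cation and delivers hydride to C7, coming back to the route at 18.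

**Step 5.** Facial discrimination may be poor for an aliphatic keto ester, and aldol self-condensation of the enolisable keto ester under amine and zinc may consume material. The fallback gives up catalyst control for resolution. It sets out from 6 and 9: the lithium acetylide of 9 (n-BuLi, THF, −78 °C) adds to the ketone of 6 to give racemic TMSE 2-{[2,5-bis(TIPSO)phenyl]ethynyl}-2-hydroxyhept-6-enoate F2, which is resolved by preparative chromatography on a chiral stationary phase, coming back at 10.

**Step 7.** The anomeric sulfonate may ionise and recombine with chloride instead of eliminating, and long heating with amine salts may degrade the propargylic ether. The fallback sets out from 12, which with PPTS in methanol gives TMSE (2R)-2-{[2,5-bis(TIPSO)phenyl]ethynyl}-6-methoxyoxane-2-carboxylate F3. Treatment with TMSOTf and i-Pr2NEt in CH2Cl2 (acetal-to-enol-ether elimination through deprotonation of the silyl-activated oxocarbenium ion) comes back at 14.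

**Step 18.** Unbuffered fluoride may enolise the ketone and open the oxepine by E1cB loss of O1, which would racemise C2 or let the freed ortho phenol close a chromanone, while buffered fluoride may leave the 2-(trimethylsilyl)ethyl ester partly intact. The fallback keeps the whole endgame acidic. It sets out from 30: HF·pyridine with extra pyridine in THF removes only the aryl silyl ethers and gives TMSE (2R)-2-[2-(2,5-dihydroxyphenyl)-2-oxoethyl]-6-[(3E)-5-{[(2E)-3-(4-hydroxyphenyl)prop-2-enoyl]oxy}-4-methylpent-3-en-1-yl]-2,3,4,7-tetrahydrooxepine-2-carboxylate F4. Acidolysis of the ester with TFA in CH2Cl2 at 0 °C (fragmentation through the β-silyl cation) then comes back at 31.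

## Further compounds

F1 | step 9 | TMSE (2R)-6-bromo-2-{[2,5-bis(TIPSO)phenyl]ethynyl}-2,3-dihydrooxepine-2-carboxylate | BrC1=CO[C@](C#Cc2cc(O[Si](C(C)C)(C(C)C)C(C)C)ccc2O[Si](C(C)C)(C(C)C)C(C)C)(C(=O)OCC[Si](C)(C)C)CC=C1
F2 | step 5 | racemic TMSE 2-{[2,5-bis(TIPSO)phenyl]ethynyl}-2-hydroxyhept-6-enoate | C=CCCCC(C#Cc1cc(O[Si](C(C)C)(C(C)C)C(C)C)ccc1O[Si](C(C)C)(C(C)C)C(C)C)(C(=O)OCC[Si](C)(C)C)O
F3 | step 7 | TMSE (2R)-2-{[2,5-bis(TIPSO)phenyl]ethynyl}-6-methoxyoxane-2-carboxylate (both C6 epimers) | COC1CCC[C@@](C#Cc2cc(O[Si](C(C)C)(C(C)C)C(C)C)ccc2O[Si](C(C)C)(C(C)C)C(C)C)(C(=O)OCC[Si](C)(C)C)O1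
F4 | step 18 | TMSE (2R)-2-[2-(2,5-dihydroxyphenyl)-2-oxoethyl]-6-[(3E)-5-{[(2E)-3-(4-hydroxyphenyl)prop-2-enoyl]oxy}-4-methylpent-3-en-1-yl]-2,3,4,7-tetrahydrooxepine-2-carboxylate | C/C(=C\CCC1=CCC[C@@](CC(=O)c2cc(O)ccc2O)(C(=O)OCC[Si](C)(C)C)OC1)COC(=O)/C=C/c1ccc(O)cc1
A1 | alternative 1 | tert-butyl (2R)-6-[(3E)-5-({(2E)-3-[4-(methoxymethoxy)phenyl]prop-2-enoyl}oxy)-4-methylpent-3-en-1-yl]-2-(2-oxobut-3-yn-1-yl)-2,3,4,7-tetrahydrooxepine-2-carboxylate | COCOc1ccc(/C=C/C(=O)OC/C(C)=C/CCC2=CCC[C@@](CC(=O)C#C)(C(=O)OC(C)(C)C)OC2)cc1
A2 | alternative 1 | 2-methoxyfuran | COc1ccco1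
A3 | alternative 1 | tert-butyl (2R)-2-[2-(5-hydroxy-2-methoxyphenyl)-2-oxoethyl]-6-[(3E)-5-({(2E)-3-[4-(methoxymethoxy)phenyl]prop-2-enoyl}oxy)-4-methylpent-3-en-1-yl]-2,3,4,7-tetrahydrooxepine-2-carboxylate | COCOc1ccc(/C=C/C(=O)OC/C(C)=C/CCC2=CCC[C@@](CC(=O)c3cc(O)ccc3OC)(C(=O)OC(C)(C)C)OC2)cc1
A4 | alternative 2 | TMSE (2R,5Z,9E)-2-{2-[2,5-bis(TBSO)phenyl]-2-oxoethyl}-11-(TBSO)-2-(methoxymethoxy)-10-methyl-6-(trimethylsilyl)undeca-5,9-dienoate | CC(C)(C)[Si](C)(C)OC/C(C)=C/CC/C(=C/CC[C@@](CC(=O)c1cc(O[Si](C)(C)C(C)(C)C)ccc1O[Si](C)(C)C(C)(C)C)(C(=O)OCC[Si](C)(C)C)OCOC)[Si](C)(C)C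
A5 | alternative 2 | TMSE (2R)-2-{2-[2,5-bis(TBSO)phenyl]-2-oxoethyl}-6-[(3E)-5-(TBSO)-4-methylpent-3-en-1-yl]-2,3,4,7-tetrahydrooxepine-2-carboxylate | CC(C)(C)[Si](C)(C)OC/C(C)=C/CCC1=CCC[C@@](CC(=O)c2cc(O[Si](C)(C)C(C)(C)C)ccc2O[Si](C)(C)C(C)(C)C)(C(=O)OCC[Si](C)(C)C)OC1
A6 | alternative 3 | TMSE (2R)-2-({2-[2,5-bis(TBSO)phenyl]-1,3-dioxolan-2-yl}methyl)-7-diazo-2-hydroxy-6-oxoheptanoate | [N-]=[N+]=CC(=O)CCC[C@@](CC1(OCCO1)c1cc(O[Si](C)(C)C(C)(C)C)ccc1O[Si](C)(C)C(C)(C)C)(C(=O)OCC[Si](C)(C)C)O
A7 | alternative 3 | TMSE (2R)-2-({2-[2,5-bis(TBSO)phenyl]-1,3-dioxolan-2-yl}methyl)-6-oxooxepane-2-carboxylate | O=C1CCC[C@@](CC2(OCCO2)c2cc(O[Si](C)(C)C(C)(C)C)ccc2O[Si](C)(C)C(C)(C)C)(C(=O)OCC[Si](C)(C)C)OC1
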